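## Retrosynthetic overview

1. The aryl C5'–O bond of the ester is made last, by direct C–H acyloxylation of the only free ring-A carbon of chalcone 11. The acyloxy group, with its (S) centre, comes from chiral-pool (S)-2-methylbutanoic acid.
2. Chalcone 11 is cut at the enone into acetophenone 8 and benzaldehyde (Claisen–Schmidt, sets the E alkene).
3. Acetophenone 8 comes from C2-symmetric 2,5-dimethoxyresorcinol 6 by Hoesch acylation; symmetry removes any regiochemical question.
4. Resorcinol 6 comes from 4-methoxyphenol by dibromination, O-methylation and double Pd-catalysed C–O hydroxylation.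
5. No ring is formed in the route; both benzene rings are bought.

Assumption: commercial (S)-(+)-2-methylbutanoic acid (≥98% ee) is the source of the single stereocentre. Primed locants (2', 4', 5' …) refer to ring A of the chalcone.

## Route

Step 1
Reactants: 1 4-methoxyphenol
Product: 3 2,6-dibromo-4-methoxyphenol, via 2-bromo-4-methoxyphenol 2 (not isolated)
Conditions: Br2 (2.05 equiv), CH2Cl2, 0 °C → rt
Reagents that add atoms: bromine, BrBr
Why: Electrophilic aromatic bromination; OH is the stronger director and its para position is blocked by OMe, so both bromines enter ortho to OH.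

Step 2
Reactants: 3 2,6-dibromo-4-methoxyphenol
Product: 4 1,3-dibromo-2,5-dimethoxybenzene
Conditions: MeI, K2CO3, acetone, reflux
Reagents that add atoms: iodomethane, CI
Why: Williamson ether synthesis (SN2) on the acidic, easily deprotonated 2,6-dibromophenol.

Step 3
Reactants: 4 1,3-dibromo-2,5-dimethoxybenzene
Product: 6 2,5-dimethoxybenzene-1,3-diol, via 3-bromo-2,5-dimethoxyphenol 5 (not isolated)
Conditions: Pd2(dba)3 (2 mol%), tBuXPhos (8 mol%), KOH (5 equiv), dioxane/H2O 1:1, 100 °C, N2; then aq. HCl
Reagents that add atoms: potassium hydroxide, [K+].[OH-]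
Why: Pd-catalysed C–O cross-coupling (hydroxylation) of aryl bromides with hydroxide; the bulky biarylphosphine favours Ar–OH reductive elimination over diaryl ether formation, and the two C–Br bonds are equivalent.

Step 4
Reactants: 6 2,5-dimethoxybenzene-1,3-diol
Product: 8 1-(2,4-dihydroxy-3,6-dimethoxyphenyl)ethan-1-one, via ketiminium chloride 7 (not isolated)
Conditions: MeCN, ZnCl2 (cat.), HCl (g), Et2O, 0 °C; then H2O, 90 °C
Reagents that add atoms: acetonitrile, CC#N; water, O
Why: Houben–Hoesch acylation; the nitrilium electrophile attacks C4 (identical to C6 by symmetry), which is ortho/para to both OH groups, and the iminium salt 7 is deactivated towards a second acylation before it is hydrolysed to the ketone.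

Step 5
Reactants: 8 1-(2,4-dihydroxy-3,6-dimethoxyphenyl)ethan-1-one; 9 benzaldehyde
Product: 11 (2E)-1-(2,4-dihydroxy-3,6-dimethoxyphenyl)-3-phenylprop-2-en-1-one, via aldol adduct 10 (not isolated)
Conditions: KOH (50% aq., 10 equiv), EtOH, 0 °C → rt, 48 h; then cold aq. HCl
Reagents that add atoms: none
Why: Claisen–Schmidt (crossed aldol) condensation; the methyl ketone enolate adds to non-enolisable benzaldehyde and E1cB dehydration of aldol 10 gives the conjugated E-enone, the thermodynamic alkene.

Step 6
Reactants: 11 (2E)-1-(2,4-dihydroxy-3,6-dimethoxyphenyl)-3-phenylprop-2-en-1-one; 12 (2S)-2-methylbutanoic acid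
Product: 16 2,4-dihydroxy-3,6-dimethoxy-5-[(2E)-3-phenylprop-2-enoyl]phenyl (2S)-2-methylbutanoate, via O-acylisourea 13 (not isolated), via peracid 14 (not isolated), via diacyl peroxide 15 (not isolated)
Conditions: 12 (2.4 equiv), DCC (2.4 equiv), ethereal H2O2 (1.2 equiv), CH2Cl2, −15 °C, cold filtration; filtrate added to 11, NaH (1.0 equiv), 15-crown-5, THF, −30 → 0 °C; then aq. HCl (peroxide kept dilute, ≤0 °C, never concentrated)
Reagents that add atoms: hydrogen peroxide, OO
Why: Proposed new method: an "acyl-Elbs" C–H acyloxylation in which the sodium 4'-phenoxide of 11 (the chelated 2'-OH stays protonated) acts as a vinylogous enolate whose only unsubstituted ring carbon, C5' (ortho to O4', para to O2', ortho to 6'-OMe), attacks the O–O σ* of peroxide 15 in an SN2-at-oxygen displacement of 2-methylbutanoate, and loss of the C5' proton restores the arene, so the aryl C–O bond is formed with the acyloxy group and its (S) centre transferred intact (DCC activation without base, no species more basic than a phenoxide, α-C–H never touched); any 4'-O-acyl by-product should drift to the same 5'-ester by base-mediated 1,2-acyl shift because the para-acyl 4'-OH is the more acidic phenol; the closest known reaction types are the Elbs persulfate oxidation of phenoxides, the ortho-benzoyloxylation of phenols with dibenzoyl peroxide and the α-benzoyloxylation of enolates with dibenzoyl peroxide, none shown with an α-stereogenic sec-alkyl diacyl peroxide or on a polyoxygenated chalcone.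

## Compound list

1 | 4-methoxyphenol | COc1ccc(O)cc1 | starting material
2 | 2-bromo-4-methoxyphenol | COc1ccc(O)c(Br)c1 | intermediate
3 | 2,6-dibromo-4-methoxyphenol | COc1cc(Br)c(O)c(Br)c1 | intermediate
4 | 1,3-dibromo-2,5-dimethoxybenzene | COc1cc(Br)c(OC)c(Br)c1 | intermediate
5 | 3-bromo-2,5-dimethoxyphenol | COc1cc(O)c(OC)c(Br)c1 | intermediate
6 | 2,5-dimethoxybenzene-1,3-diol | COc1cc(O)c(OC)c(O)c1 | intermediate
7 | 1-(2,4-dihydroxy-3,6-dimethoxyphenyl)ethan-1-iminium chloride | CC(=[NH2+])c1c(O)c(OC)c(O)cc1OC.[Cl-] | intermediate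
8 | 1-(2,4-dihydroxy-3,6-dimethoxyphenyl)ethan-1-one | CC(=O)c1c(O)c(OC)c(O)cc1OC | intermediate
9 | benzaldehyde | O=Cc1ccccc1 | starting material
10 | 1-(2,4-dihydroxy-3,6-dimethoxyphenyl)-3-hydroxy-3-phenylpropan-1-one (racemic) | COc1cc(O)c(OC)c(O)c1C(=O)CC(O)c1ccccc1 | intermediate
11 | (2E)-1-(2,4-dihydroxy-3,6-dimethoxyphenyl)-3-phenylprop-2-en-1-one | COc1cc(O)c(OC)c(O)c1C(=O)/C=C/c1ccccc1 | intermediate
12 | (2S)-2-methylbutanoic acid | CC[C@H](C)C(=O)O | starting material
13 | N,N'-dicyclohexyl-O-[(2S)-2-methylbutanoyl]isourea | CC[C@H](C)C(=O)OC(NC1CCCCC1)=NC1CCCCC1 | intermediate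
14 | (2S)-2-methylbutaneperoxoic acid | CC[C@H](C)C(=O)OO | intermediate
15 | bis[(2S)-2-methylbutanoyl] peroxide | CC[C@H](C)C(=O)OOC(=O)[C@@H](C)CC | intermediate
16 | 2,4-dihydroxy-3,6-dimethoxy-5-[(2E)-3-phenylprop-2-enoyl]phenyl (2S)-2-methylbutanoate | CC[C@H](C)C(=O)Oc1c(O)c(OC)c(O)c(C(=O)/C=C/c2ccccc2)c1OC | target

## Step count and risks

Total step count: 6. Longest linear sequence: 6 (1 → 3 → 4 → 6 → 8 → 11 → 16); benzaldehyde 9 and acid 12 enter as bought materials.

The three steps most likely to fail:

**Step 6 (the proposed new C–H acyloxylation).** The phenoxide may attack the peroxide carbonyl instead (4'-O-acylation plus peracid), electron transfer may decarboxylate the sec-alkyl peroxide, or the product may be over-oxidised. The fallback uses known chemistry and sets out from 11. Teuber oxidation with Frémy's salt (KH2PO4 buffer, acetone/H2O, rt) oxidises the free C5' position to give 2-hydroxy-3,6-dimethoxy-5-[(2E)-3-phenylprop-2-enoyl]cyclohexa-2,5-diene-1,4-dione F1. Reduction with Na2S2O4 (EtOAc/H2O) gives (2E)-1-(2,4,5-trihydroxy-3,6-dimethoxyphenyl)-3-phenylprop-2-en-1-one F2. Steglich esterification of F2 with 12 (EDC·HCl, cat. DMAP, CH2Cl2, 0 °C), followed by a brief Et3N equilibration so that the acyl group settles on O5' (the 2'-OH is chelated, the 4'-OH is the more acidic phenol and stays free), returns to the route at 16.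

**Step 3 (double Pd-catalysed hydroxylation).** The second coupling has to proceed on the electron-rich bromophenoxide 5, and the resorcinol is air-sensitive in hot base. The fallback sets out from 4 and replaces direct C–O coupling by C–B formation and oxidation. Miyaura bis-borylation (B2pin2, Pd(dppf)Cl2, KOAc, dioxane, 90 °C) gives 2,2'-(2,5-dimethoxy-1,3-phenylene)bis(4,4,5,5-tetramethyl-1,3,2-dioxaborolane) F3, and oxidation with H2O2/NaOH (THF, 0 °C) returns to the route at 6.

**Step 5 (Claisen–Schmidt on the unprotected dihydroxyacetophenone).** The 4-phenoxide lowers enolate reactivity, and the 2'-hydroxychalcone can close to a flavanone. The fallback sets out from 8 and uses a protecting group. Selective MOM protection of the non-chelated 4-OH (MOMCl, iPr2NEt, CH2Cl2, 0 °C) gives 1-[2-hydroxy-3,6-dimethoxy-4-(methoxymethoxy)phenyl]ethan-1-one F4. Condensation with 9 (KOH, EtOH, rt) gives (2E)-1-[2-hydroxy-3,6-dimethoxy-4-(methoxymethoxy)phenyl]-3-phenylprop-2-en-1-one F5, and MOM cleavage (HCl, MeOH, 40 °C) returns to the route at 11.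

## Further compounds

F1 | step 6 | 2-hydroxy-3,6-dimethoxy-5-[(2E)-3-phenylprop-2-enoyl]cyclohexa-2,5-diene-1,4-dione | COC1=C(O)C(=O)C(OC)=C(C(=O)/C=C/c2ccccc2)C1=O
F2 | step 6 | (2E)-1-(2,4,5-trihydroxy-3,6-dimethoxyphenyl)-3-phenylprop-2-en-1-one | COc1c(O)c(O)c(OC)c(O)c1C(=O)/C=C/c1ccccc1
F3 | step 3 | 2,2'-(2,5-dimethoxy-1,3-phenylene)bis(4,4,5,5-tetramethyl-1,3,2-dioxaborolane) | COc1cc(B2OC(C)(C)C(C)(C)O2)c(OC)c(B2OC(C)(C)C(C)(C)O2)c1
F4 | step 5 | 1-[2-hydroxy-3,6-dimethoxy-4-(methoxymethoxy)phenyl]ethan-1-one | COCOc1cc(OC)c(C(C)=O)c(O)c1OC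
F5 | step 5 | (2E)-1-[2-hydroxy-3,6-dimethoxy-4-(methoxymethoxy)phenyl]-3-phenylprop-2-en-1-one | COCOc1cc(OC)c(C(=O)/C=C/c2ccccc2)c(O)c1OC
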